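**Retrosynthetic overview**
1. Endgame: C12–C13 is made by B-alkyl Suzuki–Miyaura coupling of a C9-vinyl bicycle with a (Z)-β-iodo enoate from propargyl alcohol (anti hydroiodination fixes the 13E geometry). O-acetylation follows, and both acids are then freed together from tert-butyl esters.
2. C6=C7 goes back to a 6-ketone (kinetic enol triflate, formate reduction). The ketone goes back to hydroboration of a C5=C6 alkene, which also puts H-5 anti to C20.
3. Feature used: in ring B (C5–C10) the C6–C7 bond links the termini of a 1,5-diene, C6=C5–C10–C9–C8=C7, folded about quaternary C10. One end is a methylene on ring A, the other the acrylate bearing C17. A Lewis acid drives C6 onto C7, the C11 carboxylate catches the C5 cation before it can fragment, and the lactone bridge is then opened to the C5=C6 alkene.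
4. The diene comes from Ireland–Claisen rearrangement of β-cyclogeranyl methyl itaconate (C9–C10 bond, C10 quaternary), made from β-cyclocitral and itaconic anhydride and resolved as the acid. The rearrangement should give C9 epimeric to the target, which is what holds the carboxylate over C5. C9 is inverted afterwards through the ketene.
5. Ring order: ring A is bought and ring B closes in the key step. The lactone is a temporary bridge.

Key step: step 7

Numbering: labdane numbering (C1–C10 decalin, C11–C16 side chain, C17 the carboxyl carbon on C8, C18/C19 on C4, C20 on C10).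
Resolution: the salt of the wanted acid enantiomer with 1-phenylethylamine is made the less soluble one by the choice of amine enantiomer, and the assignment is checked by X-ray analysis of the salt.

Step 1
Reactants: 1 β-cyclocitral
Product: 2 β-cyclogeraniol
Conditions: NaBH4, MeOH, 0 °C
Reagents that add atoms: none
Why: Borohydride 1,2-reduction of a hindered enal; the tetrasubstituted C5=C10 alkene is untouched and no stereocentre is formed.

Step 2
Reactants: 2 β-cyclogeraniol; 3 itaconic anhydride
Product: 4 4-(β-cyclogeranyl) hydrogen itaconate
Conditions: toluene, 70 °C, no amine base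
Reagents that add atoms: none
Why: Alcoholysis of an unsymmetrical anhydride at the unconjugated, less hindered carbonyl next to CH2, which puts the allyl ester on the future C11 and leaves the acrylic acid (C17) free; amines are left out because they isomerise 3 to citraconic anhydride.

Step 3
Reactants: 4 4-(β-cyclogeranyl) hydrogen itaconate
Product: 5 1-methyl 4-(β-cyclogeranyl) itaconate
Conditions: MeI, KHCO3, DMF, 23 °C
Reagents that add atoms: iodomethane, CI
Why: SN2 O-alkylation of the carboxylate with a base too weak to move the alkene into conjugation; diazoalkanes are avoided because they cycloadd to acrylates.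

Step 4
Reactants: 5 1-methyl 4-(β-cyclogeranyl) itaconate
Product: 9 racemic Claisen acid (C9 epimeric to the target), via lithium dienolate 6 (not isolated), via silyl ketene acetal 7 (not isolated), via trimethylsilyl ester 8 (not isolated)
Conditions: LiN(iPr)2, THF–DMPU 4:1, −78 °C (slow addition of 5); Me3SiCl, −78 → 23 °C; toluene, 90 °C; aq. citric acid
Reagents that add atoms: none
Why: Ireland–Claisen rearrangement: deprotonation of the doubly activated C9H2 and O-silylation give a ketene acetal whose [3,3] shift across O–C6–C5=C10 forms C9–C10, makes C10 quaternary and releases the C5=C6 methylene; the chair that keeps H-9 (not the acrylate) over ring A and the silyloxy group away from the C4 methyls should dominate and sets C9 relative to C10 with the carboxyl anti to C20 in the folded rotamer (racemic at this stage).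

Step 5
Reactants: 9 racemic Claisen acid
Product: 10 1-phenylethylammonium salt of the (2R,1'S) acid
Conditions: 1-phenylethylamine (0.5 equiv; amine enantiomer chosen to deposit the salt of the (2R,1'S) acid), EtOAc–heptane, crystallised to constant rotation
Reagents that add atoms: 1-phenylethylamine, CC(N)c1ccccc1
Why: Classical resolution through diastereomeric ammonium salts by the half-equivalent method, which fixes the absolute configuration at C10 (and C9) and purges any minor Claisen diastereomer.

Step 6
Reactants: 10 1-phenylethylammonium salt
Product: 11 (2R)-3-(methoxycarbonyl)-2-[(1S)-1,3,3-trimethyl-2-methylidenecyclohexyl]but-3-enoic acid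
Conditions: 1 M HCl, Et2O, 0 °C, short contact
Reagents that add atoms: none
Why: Acid–base release of the carboxylic acid, kept cold and brief because a γ,δ-unsaturated acid with a 1,1-disubstituted alkene can protolactonise.

Step 7
Reactants: 11 resolved diene acid
Product: 14 bridged γ-lactone ester (ring B closed; C8 epimers), via dichloroaluminium carboxylate 12 (not isolated), via lactone aluminium enolate 13 (not isolated)
Conditions: MeAlCl2 (2.5 equiv, hexanes), CH2Cl2, −78 → 0 °C; poured into ice-cold 1 M HCl
Reagents that add atoms: none
Why: Proposed new method: one equivalent of MeAlCl2 converts the acid into its dichloroaluminium carboxylate with loss of methane, so that no Brønsted acid remains to protonate C6, and the excess binds the C17 ester carbonyl, whereupon C6, the unsubstituted end of the ring A methylene, adds to C7 through a chair-like fold of the 1,5-diene and leaves positive charge on tertiary C5 and an aluminium enolate at C8. The closest known reactions are the alkylaluminium halide-promoted additions of 1,1-disubstituted alkenes to acrylates and the acid-catalysed Cope rearrangement of 2-acyl-1,5-dienes, which runs through the same cyclohexyl cation; a concerted ene path is not available because neither C4 nor C10 bears hydrogen. Ring B closes 6-endo-trig with respect to both alkenes and the lactone bridge closes 5-exo at C5. The untested element is the interception: in 11 the C11 carboxylate sits axial on the nascent ring B, 1,3-diaxial to the empty orbital at C5, so that C5–O bonding should outrun cleavage of C9–C10 (the Cope outcome) and methyl shifts from C4 or C10. C5 is fixed by this tether, since the oxygen can only reach the face opposite C20, whereas C8 arises without control when the enolate is protonated at the quench and is settled in step 8. The step needs C6-to-C7 regioselectivity, which the polarity of both partners dictates, and chemoselectivity against protolactonisation, which the proton-scavenging Al–CH3 bond secures.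

Step 8
Reactants: 14 bridged γ-lactone ester
Product: 16 5-ene acid ester with C9 still epimeric, via trimethylsilyl ester 15 (not isolated)
Conditions: Me3SiOTf, 2,6-lutidine, CH2Cl2, 0 → 23 °C; then NaOMe, MeOH, 50 °C; cold dilute HCl to pH 4
Reagents that add atoms: none
Why: Silyl triflate cleavage of a tert-alkyl carboxylate (the E1-type reaction used for tert-butyl esters): O-silylation ionises the crowded C5–O bond, C6 is the sole source of a β-proton since C4 and C10 are fully substituted, fragmentation is no longer possible because C8 is now a plain ester carbon, and the methoxide equilibration then moves the C17 ester equatorial, away from syn-axial C20, while the C11 carboxylate shields C9.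

Step 9
Reactants: 16 5-ene acid ester (9-epi)
Product: 19 5-ene acid ester with the target configuration at C8 C9 C10, via acid chloride 17 (not isolated), via ketene 18 (not isolated)
Conditions: 1-chloro-N,N,2-trimethylprop-1-en-1-amine, CH2Cl2, 0 °C; Et3N, toluene, 50 °C; then THF–H2O, 0 °C
Reagents that add atoms: water, O
Why: Epimerisation through a ketene: neutral acid chloride formation and dehydrochlorination erase C9, and the acid enol formed on hydration should be protonated on carbon from the face opposite the adjacent axial C20 methyl, leaving H-9 anti to C20 and C11 equatorial; base equilibration is not relied on because a carboxylate hardly enolises and the equatorial preference next to quaternary C10 is expected to be small.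

Step 10
Reactants: 19 5-ene acid ester
Product: 21 6-oxo 11-aldehyde methyl ester, via bis-boryl intermediate 20 (not isolated)
Conditions: BH3·SMe2 (4 equiv), THF, 0 → 45 °C; then N-methylmorpholine N-oxide, [N(C3H7)4][RuO4] (5 mol %), 4 Å sieves, CH2Cl2, 23 °C
Reagents that add atoms: N-methylmorpholine N-oxide, C[N+]1([O-])CCOCC1
Why: Borane reduction of the acid and hydroboration of the trisubstituted alkene followed by one-pot N-oxide/perruthenate oxidation of the C–B and C–O–B bonds: boron goes to C6 and hydrogen to C5 by syn addition on the face opposite C20 and the axial C4 methyl (trans fusion, still correctable next to the ketone), and since no free C11 alkoxide is released it cannot lactonise onto the C17 ester.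

Step 11
Reactants: 21 6-oxo 11-aldehyde methyl ester
Product: 22 9-vinyl 6-ketone methyl ester
Conditions: Ph3PCH3Br, KN(SiMe3)2, THF, 0 °C; then 21, −78 → 0 °C
Reagents that add atoms: methyltriphenylphosphonium bromide, C[P+](c1ccccc1)(c1ccccc1)c1ccccc1.[Br-]
Why: Wittig methylenation: the aldehyde reacts far faster than the 6-ketone buried between C5 and the C4 methyls, and low temperature without excess base keeps C9 intact until it is no longer acidic.

Step 12
Reactants: 22 9-vinyl 6-ketone methyl ester
Product: 23 9-vinyl 6-keto 17-acid
Conditions: LiOH, THF–MeOH–H2O, 50 °C; 1 M HCl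
Reagents that add atoms: lithium hydroxide, [Li+].[OH-]
Why: Saponification carried out while ring B is still saturated, so that base can only confirm the thermodynamic arrangement (equatorial C17, trans-fused C5) and cannot draw an alkene into conjugation.

Step 13
Reactants: 23 9-vinyl 6-keto 17-acid
Product: 24 tert-butyl ester of 23
Conditions: Cl3CC(=NH)OtBu, BF3·OEt2 (cat.), CH2Cl2–cyclohexane, 23 °C
Reagents that add atoms: tert-butyl 2,2,2-trichloroacetimidate, CC(C)(C)OC(=N)C(Cl)(Cl)Cl
Why: Acid-catalysed O-tert-butylation with the trichloroacetimidate, which alkylates the carboxyl oxygen and is therefore insensitive to the hindrance at C17, and gives an ester removable at the end without base.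

Step 14
Reactants: 24 tert-butyl keto ester
Product: 26 C6 enol triflate (C6=C7), via potassium enolate 25 (not isolated)
Conditions: KN(SiMe3)2 (1.05 equiv), THF, −78 °C; PhNTf2, −78 → 0 °C
Reagents that add atoms: N-phenylbis(trifluoromethanesulfonimide), O=S(=O)(N(c1ccccc1)S(=O)(=O)C(F)(F)F)C(F)(F)F
Why: Kinetic enolate formation and O-triflation: the bulky amide takes a C7 proton rather than the tertiary H-5 locked between C4 and C10 or the less acidic H-8, so C5 and C8 are not touched.

Step 15
Reactants: 26 C6 enol triflate
Product: 27 tert-butyl 9-vinyl 6-ene 17-oate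
Conditions: Pd(OAc)2 (5 mol %), PPh3, HCO2H, Et3N, DMF, 60 °C
Reagents that add atoms: none
Why: Palladium-catalysed formate reduction of an enol triflate (oxidative addition to zerovalent palladium, decarboxylation of the formate, reductive elimination) puts hydrogen on C6 and leaves C6=C7, and Et3N is too weak to remove the now allylic H-8.

Step 16
Reactants: 28 propargyl alcohol
Product: 29 tert-butyldimethylsilyl propargyl ether
Conditions: TBSCl, imidazole, CH2Cl2, 23 °C
Reagents that add atoms: tert-butyldimethylsilyl chloride, CC(C)(C)[Si](C)(C)Cl
Why: Standard silylation that masks the hydroxyl proton before the alkyne is lithiated.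

Step 17
Reactants: 29 silyl propargyl ether
Product: 31 tert-butyl 4-(silyloxy)but-2-ynoate, via lithium acetylide 30 (not isolated)
Conditions: n-BuLi, THF, −78 °C; Boc2O, −78 → 0 °C
Reagents that add atoms: di-tert-butyl dicarbonate, CC(C)(C)OC(=O)OC(=O)OC(C)(C)C
Why: Acylation of a lithium acetylide with the dicarbonate installs C15 directly as its tert-butyl ester.

Step 18
Reactants: 31 tert-butyl 4-(silyloxy)but-2-ynoate
Product: 32 tert-butyl 4-hydroxybut-2-ynoate
Conditions: camphorsulfonic acid (cat.), MeOH, 0 → 23 °C
Reagents that add atoms: none
Why: Mild acid methanolysis of a primary silyl ether, which spares the tert-butyl ester and avoids basic fluoride on a Michael-accepting ynoate.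

Step 19
Reactants: 32 tert-butyl 4-hydroxybut-2-ynoate
Product: 33 tert-butyl (Z)-4-hydroxy-3-iodobut-2-enoate
Conditions: NaI, AcOH, MeCN, 70 °C
Reagents that add atoms: sodium iodide, [Na+].[I-]
Why: Conjugate hydroiodination of an ynoate: iodide adds to C13 and the allenolate is protonated anti, giving iodine cis and CH2OH trans to the ester, which is the geometry needed after a retentive coupling and one in which no butenolide can form.

Step 20
Reactants: 27 tert-butyl 9-vinyl 6-ene 17-oate; 33 tert-butyl (Z)-4-hydroxy-3-iodobut-2-enoate
Product: 35 16-hydroxy bis(tert-butyl) ester, via B-alkyl-9-BBN 34 (not isolated)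
Conditions: 9-BBN dimer, THF, 0 → 23 °C; then 33, PdCl2(dppf) (5 mol %), AsPh3, aq. K3PO4, DMF, 23 °C
Reagents that add atoms: none
Why: Hydroboration and B-alkyl Suzuki–Miyaura coupling: 9-BBN selects the monosubstituted vinyl group over the hindered ring alkene and places boron on C12, the coupling forms C12–C13 with retention of alkene geometry under aqueous phosphate at room temperature (which should spare H-8), and the free alcohol is used because an allylic acetate could ionise on zerovalent palladium.

Step 21
Reactants: 35 16-hydroxy bis(tert-butyl) ester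
Product: 36 16-acetoxy bis(tert-butyl) ester
Conditions: Ac2O, pyridine, DMAP (cat.), CH2Cl2, 0 °C
Reagents that add atoms: acetic anhydride, CC(=O)OC(C)=O
Why: Routine acylation of the only free hydroxyl group, done while both carboxyl groups are still masked so that no mixed anhydride can form at C17.

Step 22
Reactants: 36 16-acetoxy bis(tert-butyl) ester
Product: 37 target CNP0108723.1
Conditions: CF3CO2H–CH2Cl2 1:4, 0 → 23 °C
Reagents that add atoms: none
Why: Acidolysis of both tert-butyl esters with loss of isobutene, a base-free release that keeps the primary acetate, the 13E enoate, the β,γ-position of C6=C7 and the configuration at C8.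

**Compound list**
1 | β-cyclocitral (2,6,6-trimethylcyclohex-1-ene-1-carbaldehyde) | CC1=C(C=O)C(C)(C)CCC1 | starting material
2 | β-cyclogeraniol ((2,6,6-trimethylcyclohex-1-en-1-yl)methanol) | CC1=C(CO)C(C)(C)CCC1 | intermediate
3 | itaconic anhydride | C=C1CC(=O)OC1=O | starting material
4 | 2-methylidene-4-oxo-4-[(2,6,6-trimethylcyclohex-1-en-1-yl)methoxy]butanoic acid | OC(=O)C(=C)CC(=O)OCC1=C(C)CCCC1(C)C | intermediate
5 | 1-methyl 4-[(2,6,6-trimethylcyclohex-1-en-1-yl)methyl] 2-methylidenebutanedioate | COC(=O)C(=C)CC(=O)OCC1=C(C)CCCC1(C)C | intermediate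
6 | lithium dienolate of 5 (alkenyl group cis to OLi) | C=C(C(=O)OC)/C=C(\O[Li])OCC1=C(C)CCCC1(C)C | intermediate
7 | trimethylsilyl ketene acetal of 5 (alkenyl group cis to OSi) | C=C(C(=O)OC)/C=C(\O[Si](C)(C)C)OCC1=C(C)CCCC1(C)C | intermediate
8 | trimethylsilyl ester of 9 (racemic; the enantiomer carried on is drawn) | C[Si](C)(C)OC(=O)[C@@H](C(=C)C(=O)OC)[C@]1(C)CCCC(C)(C)C1=C | intermediate
9 | (±)-(2R*)-3-(methoxycarbonyl)-2-[(1S*)-1,3,3-trimethyl-2-methylidenecyclohexyl]but-3-enoic acid (racemic; the enantiomer carried on is drawn) | OC(=O)[C@@H](C(=C)C(=O)OC)[C@]1(C)CCCC(C)(C)C1=C | intermediate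
10 | 1-phenylethylammonium salt of the (2R,1'S) acid (hand of the amine not drawn, here or in step 5) | [O-]C(=O)[C@@H](C(=C)C(=O)OC)[C@]1(C)CCCC(C)(C)C1=C.CC([NH3+])c1ccccc1 | intermediate
11 | (2R)-3-(methoxycarbonyl)-2-[(1S)-1,3,3-trimethyl-2-methylidenecyclohexyl]but-3-enoic acid (key-step precursor; C10 as in the target, C9 epimeric) | OC(=O)[C@@H](C(=C)C(=O)OC)[C@]1(C)CCCC(C)(C)C1=C | intermediate
12 | dichloroaluminium carboxylate of 11 | Cl[Al](Cl)OC(=O)[C@@H](C(=C)C(=O)OC)[C@]1(C)CCCC(C)(C)C1=C | intermediate
13 | aluminium enolate (C8=C17) of the bridged lactone | COC(O[Al](Cl)Cl)=C1CC[C@@]23OC(=O)[C@@H]1[C@]2(C)CCCC3(C)C | intermediate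
14 | bridged γ-lactone ester: decalin with C11(=O)–O–C5 bridge, O-5 and C11 on the face opposite C20, C17 methyl ester on C8 (C8 epimers) | COC(=O)C1CC[C@@]23OC(=O)[C@@H]1[C@]2(C)CCCC3(C)C | intermediate
15 | trimethylsilyl ester of the 5-ene acid (9-epi, C8 epimers) | C[Si](C)(C)OC(=O)[C@H]1C(C(=O)OC)CC=C2C(C)(C)CCC[C@@]12C | intermediate
16 | 5-ene bicyclic 11-acid 17-methyl ester, 9-epi: C11 axial and anti to C20, C17 equatorial (H-8 on the C20 face) | O=C(O)[C@H]1[C@@H](C(=O)OC)CC=C2C(C)(C)CCC[C@@]12C | intermediate
17 | acid chloride of 16 | O=C(Cl)[C@H]1[C@@H](C(=O)OC)CC=C2C(C)(C)CCC[C@@]12C | intermediate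
18 | C9=C11=O ketene | O=C=C1[C@@H](C(=O)OC)CC=C2C(C)(C)CCC[C@@]12C | intermediate
19 | 5-ene bicyclic 11-acid 17-methyl ester, H-9 anti to C20, C11 and C17 both equatorial | O=C(O)[C@@H]1[C@@H](C(=O)OC)CC=C2C(C)(C)CCC[C@@]12C | intermediate
20 | 6-boryl 11-boryloxy intermediate (drawn as the BH2 species; H-5 and B-6 on the face opposite C20) | BOC[C@@H]1[C@@H](C(=O)OC)C[C@@H](B)[C@@H]2C(C)(C)CCC[C@@]12C | intermediate
21 | trans-decalin 6-ketone, 11-aldehyde, 17-methyl ester | O=C[C@@H]1[C@@H](C(=O)OC)CC(=O)[C@@H]2C(C)(C)CCC[C@@]12C | intermediate
22 | 9-vinyl 6-ketone 17-methyl ester | C=C[C@@H]1[C@@H](C(=O)OC)CC(=O)[C@@H]2C(C)(C)CCC[C@@]12C | intermediate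
23 | 9-vinyl 6-keto 17-acid | C=C[C@@H]1[C@@H](C(=O)O)CC(=O)[C@@H]2C(C)(C)CCC[C@@]12C | intermediate
24 | 9-vinyl 6-ketone 17-tert-butyl ester | C=C[C@@H]1[C@@H](C(=O)OC(C)(C)C)CC(=O)[C@@H]2C(C)(C)CCC[C@@]12C | intermediate
25 | potassium C6=C7 enolate of 24 | C=C[C@@H]1[C@@H](C(=O)OC(C)(C)C)C=C(O[K])[C@@H]2C(C)(C)CCC[C@@]12C | intermediate
26 | C6 enol triflate | C=C[C@@H]1[C@@H](C(=O)OC(C)(C)C)C=C(OS(=O)(=O)C(F)(F)F)[C@@H]2C(C)(C)CCC[C@@]12C | intermediate
27 | tert-butyl 9-vinyl 6-ene 17-oate | C=C[C@@H]1[C@@H](C(=O)OC(C)(C)C)C=C[C@@H]2C(C)(C)CCC[C@@]12C | intermediate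
28 | propargyl alcohol | C#CCO | starting material
29 | tert-butyldimethyl(prop-2-yn-1-yloxy)silane | C#CCO[Si](C)(C)C(C)(C)C | intermediate
30 | lithium acetylide of 29 | [Li]C#CCO[Si](C)(C)C(C)(C)C | intermediate
31 | tert-butyl 4-[(tert-butyldimethylsilyl)oxy]but-2-ynoate | CC(C)(C)OC(=O)C#CCO[Si](C)(C)C(C)(C)C | intermediate
32 | tert-butyl 4-hydroxybut-2-ynoate | CC(C)(C)OC(=O)C#CCO | intermediate
33 | tert-butyl (Z)-4-hydroxy-3-iodobut-2-enoate | OC/C(I)=C/C(=O)OC(C)(C)C | intermediate
34 | B-(C12-alkyl)-9-borabicyclo[3.3.1]nonane from 27 | B1(CC[C@@H]2[C@@H](C(=O)OC(C)(C)C)C=C[C@@H]3C(C)(C)CCC[C@@]23C)C2CCCC1CCC2 | intermediate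
35 | 16-hydroxy 15,17-bis(tert-butyl) ester (13E) | OC/C(=C/C(=O)OC(C)(C)C)CC[C@@H]1[C@@H](C(=O)OC(C)(C)C)C=C[C@@H]2C(C)(C)CCC[C@@]12C | intermediate
36 | 16-acetoxy 15,17-bis(tert-butyl) ester (13E) | CC(=O)OC/C(=C/C(=O)OC(C)(C)C)CC[C@@H]1[C@@H](C(=O)OC(C)(C)C)C=C[C@@H]2C(C)(C)CCC[C@@]12C | intermediate
37 | CNP0108723.1, (5R,8S,9R,10S,13E)-16-acetoxylabda-6,13-diene-15,17-dioic acid | CC(=O)OC/C(=C/C(=O)O)CC[C@@H]1[C@@H](C(=O)O)C=C[C@@H]2C(C)(C)CCC[C@@]12C | target

Total step count: 22. Longest linear sequence: 18 steps (steps 1–15 and 20–22).

**The three steps most likely to fail**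

1. Step 7.
   - What may go wrong: the cyclohexyl cation fragments along C9–C10 (completing a Lewis acid-catalysed Cope rearrangement). It may also revert to the diene, be captured by chloride, or suffer methyl migration before the carboxylate closes on C5.
   - Fallback (known chemistry, same C6–C7 bond, radical instead of cation): setting out from 11, iodolactonisation (I2, NaHCO3, MeCN–H2O, 0 °C) lets the carboxylate add to C5 by axial attack anti to C20. The other face is flanked by the axial methyls on C4 and C10. This gives the iodomethyl γ-lactone F1.
   - Slow addition of Bu3SnH and AIBN in benzene at 80 °C then generates the C6 radical. It closes 6-endo onto the unsubstituted terminus C7 of the α-substituted acrylate, and hydrogen transfer to the C8 radical brings the route back at 14.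

2. Step 4.
   - What may go wrong: anionic oligomerisation by conjugate addition of the dienolate to unreacted acrylate, γ-protonation that moves the alkene into conjugation, and decay of the ketene acetal during the slow [3,3] shift onto a tetrasubstituted alkene.
   - Fallback: the dienolate is reached by deconjugative enolisation of a substrate that has no terminal acrylate. Setting out from 2, heating with citraconic anhydride (attack at the carbonyl remote from the methyl group) gives the β-cyclogeranyl hydrogen citraconate F2.
   - MeI/KHCO3 then gives the methyl β-cyclogeranyl citraconate F3. LiN(iPr)2 in THF–DMPU removes a γ-proton from the vinylic methyl group and produces the same dienolate 6. The route then continues as in step 4 and comes back at 9.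

3. Step 9.
   - What may go wrong: incomplete dehydrochlorination (direct hydrolysis then retains C9) and poor facial selectivity when the acid enol is protonated.
   - Fallback: C9 is inverted one oxidation level lower. Setting out from 16, the conditions of step 10 give the 9-epi keto aldehyde F4, and Me3SiOTf/Et3N in CH2Cl2 converts it into the bis(silyl enol ether) F5.
   - Bu4NF/AcOH in THF at −78 °C releases both carbonyl groups, with kinetic protonation of C9 on the face opposite C20. The route comes back at 21.

**Further compounds**
F1 | step 7 | iodomethyl γ-lactone from 11 (O-5 anti to C20, CH2I equatorial on ring A, acrylate on C9) | C=C(C(=O)OC)[C@@H]1C(=O)O[C@@]2(CI)C(C)(C)CCC[C@@]12C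
F2 | step 4 | (Z)-2-methyl-4-oxo-4-[(2,6,6-trimethylcyclohex-1-en-1-yl)methoxy]but-2-enoic acid | OC(=O)/C(C)=C\C(=O)OCC1=C(C)CCCC1(C)C
F3 | step 4 | 1-methyl 4-(β-cyclogeranyl) citraconate | COC(=O)/C(C)=C\C(=O)OCC1=C(C)CCCC1(C)C
F4 | step 9 | 9-epi 6-oxo 11-aldehyde methyl ester | O=C[C@H]1[C@@H](C(=O)OC)CC(=O)[C@@H]2C(C)(C)CCC[C@@]12C
F5 | step 9 | bis(trimethylsilyl enol ether) (C9=C11 and C6=C7) | C[Si](C)(C)OC=C1[C@@H](C(=O)OC)C=C(O[Si](C)(C)C)[C@@H]2C(C)(C)CCC[C@@]12C
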